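**Plan**
- Retrosynthesis: the C7 benzoate is removed last; ring C is then cut across C2=C3, leaving on ring A an acyl ylide at C4a and a benzoate on the C8a oxygen; the ylide goes back to a chloroacetyl group put on by aryl lithiation; the piperidine is cut at N–C6' and C2'–C3'.
- Enabling feature: in ring C, C3 is the carbon alpha to the C4 ketone and C2 carries phenyl and O1, so C2 is a benzoate carbonyl on O1 in disguise. The two partners sit ortho on ring A and can be joined by an ester Wittig reaction in a neutral medium.
- Forward order: ring A is bought as 5-methoxyresorcinol; the C8 carbon is added by formylation; the piperidine ring closes next by Grignard addition and N-alkylation; the C4 side chain follows; ring C closes last, the phenyl ring arriving with benzoyl chloride.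
- Stereochemistry: the only stereocentre, C2' (R), is set in the Grignard addition to an (S)-tert-butanesulfinyl aldimine. It is protected afterwards by avoiding hot acid and strong base, which could open the electron-rich benzylic C2'–N bond.

Key step: step 10

Remark: flavone numbering (O1, C2, C3, C4, C4a, C5 to C8, C8a; piperidine atoms primed) is used for the matching atoms of every intermediate. The sense of induction in step 4 is taken from the magnesium-chelated chair model for N-tert-butanesulfinyl aldimines and would be confirmed on 9 or 10 before going on.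

Step 1
Reactants: 1 5-methoxyresorcinol
Product: 2 1-methoxy-3,5-bis(methoxymethoxy)benzene
Conditions: NaH, MOMCl, DMF, 0 °C to rt
Reagents that add atoms: chloromethyl methyl ether, COCCl
Why: Double Williamson etherification of the two phenoxides installs acetal groups that later direct ortho-lithiation and can be removed by acid methanolysis.

Step 2
Reactants: 2 1-methoxy-3,5-bis(methoxymethoxy)benzene
Product: 4 4-methoxy-2,6-bis(methoxymethoxy)benzaldehyde, via aryllithium 3 (not isolated)
Conditions: n-BuLi, TMEDA, THF, 0 °C; DMF, -78 °C to rt; aq. AcOH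
Reagents that add atoms: N,N-dimethylformamide, CN(C)C=O
Why: Directed ortho-metalation should occur at the carbon flanked by both methoxymethoxy groups, which act together and direct more strongly than methoxy, and formylation of the aryllithium with DMF supplies the future C2'.

Step 3
Reactants: 4 4-methoxy-2,6-bis(methoxymethoxy)benzaldehyde; 5 (S)-tert-butanesulfinamide
Product: 6 (S,E)-N-[4-methoxy-2,6-bis(methoxymethoxy)benzylidene]-2-methylpropane-2-sulfinamide
Conditions: Ti(OEt)4, THF, 65 °C
Reagents that add atoms: none
Why: Ti(OEt)4-mediated condensation of an aldehyde with tert-butanesulfinamide gives the E-configured N-sulfinyl aldimine, the titanium alkoxide activating the hindered carbonyl and taking up the water.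

Step 4
Reactants: 6 (S,E)-N-[4-methoxy-2,6-bis(methoxymethoxy)benzylidene]-2-methylpropane-2-sulfinamide; 7 1-bromo-4-chlorobutane
Product: 9 (S)-N-{(1R)-5-chloro-1-[4-methoxy-2,6-bis(methoxymethoxy)phenyl]pentyl}-2-methylpropane-2-sulfinamide, via 4-chlorobutylmagnesium bromide 8 (not isolated)
Conditions: 7, Mg, Et2O, rt; then 6, CH2Cl2, -48 °C to rt; H2O
Reagents that add atoms: none
Why: Grignard addition to an N-tert-butanesulfinyl aldimine in a non-coordinating solvent should pass through a six-membered chair with magnesium bound to the sulfinyl oxygen and tert-butyl equatorial, so the (S)-sulfur directs the 4-chlorobutyl group to the face that makes C2' (R), while the primary chloride is inert to the Grignard reagent at this temperature.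

Step 5
Reactants: 9 (S)-N-{(1R)-5-chloro-1-[4-methoxy-2,6-bis(methoxymethoxy)phenyl]pentyl}-2-methylpropane-2-sulfinamide
Product: 10 (2R)-1-[(S)-tert-butylsulfinyl]-2-[4-methoxy-2,6-bis(methoxymethoxy)phenyl]piperidine
Conditions: NaH, DMF, 0 °C to rt
Reagents that add atoms: none
Why: The deprotonated sulfinamide nitrogen displaces the primary chloride in a 6-exo-tet intramolecular N-alkylation, which closes the piperidine ring without touching the benzylic stereocentre.

Step 6
Reactants: 10 (2R)-1-[(S)-tert-butylsulfinyl]-2-[4-methoxy-2,6-bis(methoxymethoxy)phenyl]piperidine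
Product: 12 (2R)-2-[4-methoxy-2,6-bis(methoxymethoxy)phenyl]-1-methylpiperidine, via NH-piperidine 11 (not isolated)
Conditions: HCl (4 M in dioxane), MeOH, 0 °C, short time; evaporate; then Et3N, aq. CH2O, NaBH(OAc)3, CH2Cl2, rt
Reagents that add atoms: formaldehyde, C=O
Why: Cold acid methanolysis cleaves the N–S bond of the sulfinamide much faster than the aryl methoxymethyl acetals, and reductive amination of the freed secondary amine with formaldehyde and NaBH(OAc)3 gives the N-methyl amine without hot acid that could ionise the benzylic C2'–N bond.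

Step 7
Reactants: 12 (2R)-2-[4-methoxy-2,6-bis(methoxymethoxy)phenyl]-1-methylpiperidine; 13 2-chloro-N-methoxy-N-methylacetamide
Product: 15 2-chloro-1-{6-methoxy-2,4-bis(methoxymethoxy)-3-[(2R)-1-methylpiperidin-2-yl]phenyl}ethan-1-one, via aryllithium 14 (not isolated)
Conditions: n-BuLi, TMEDA, THF, -20 to 0 °C; then 13, -78 °C; AcOH quench at -78 °C; crude product used at once
Reagents that add atoms: none
Why: Directed ortho-metalation at one of the two equivalent ring positions between methoxymethoxy and methoxy, then acylation of the aryllithium by the N-methoxy-N-methylamide (Weinreb ketone synthesis), stops at the ketone stage through the chelated tetrahedral adduct and places the chloroacetyl group on the future C4a.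

Step 8
Reactants: 15 2-chloro-1-{6-methoxy-2,4-bis(methoxymethoxy)-3-[(2R)-1-methylpiperidin-2-yl]phenyl}ethan-1-one; 16 triphenylphosphine
Product: 18 (2-{2,4-dihydroxy-6-methoxy-3-[(2R)-1-methylpiperidin-2-yl]phenyl}-2-oxoethyl)triphenylphosphonium chloride hydrochloride, via bis-MOM phosphonium chloride 17 (not isolated)
Conditions: PPh3, THF, 60 °C; then HCl (3 M in MeOH), rt; evaporate
Reagents that add atoms: hydrogen chloride, Cl
Why: SN2 displacement of the alpha-chloro ketone by triphenylphosphine gives the phenacylphosphonium salt (chloride rather than bromide avoids halophilic attack), and acid-catalysed acetal exchange with methanol then frees both phenols, the electron-poor phosphonium ketone on ring A weakening the push that could open the C2'–N bond.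

Step 9
Reactants: 18 (2-{2,4-dihydroxy-6-methoxy-3-[(2R)-1-methylpiperidin-2-yl]phenyl}-2-oxoethyl)triphenylphosphonium chloride hydrochloride; 19 benzoyl chloride
Product: 20 (R)-5-methoxy-2-(1-methylpiperidin-2-yl)-4-[(triphenylphosphoranylidene)acetyl]-1,3-phenylene dibenzoate
Conditions: BzCl (2.3 equiv), pyridine, CH2Cl2, 0 °C; cold aq. NaHCO3 work-up
Reagents that add atoms: benzoyl chloride, O=C(Cl)c1ccccc1
Why: Pyridine-mediated O-acylation consumes two equivalents of benzoyl chloride, one on each phenol of the ortho-hydroxyphenacyl phosphonium salt (a known reaction of such hydroxy ylide precursors, the weakly basic medium keeping the alpha-carbon protonated and unacylated), and the bicarbonate work-up then removes the remaining HCl to leave the neutral, isolable stabilised ylide.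

Step 10
Reactants: 20 (R)-5-methoxy-2-(1-methylpiperidin-2-yl)-4-[(triphenylphosphoranylidene)acetyl]-1,3-phenylene dibenzoate
Product: 21 (R)-5-methoxy-8-(1-methylpiperidin-2-yl)-4-oxo-2-phenyl-4H-chromen-7-yl benzoate
Conditions: toluene, 110 °C, N2
Reagents that add atoms: none
Why: On heating, the ylide carbon (the future C3) adds to the carbonyl of the benzoate on the C8a oxygen, the betaine closes to an oxaphosphetane, and cycloreversion gives the C2=C3 double bond and triphenylphosphine oxide. The closest known reaction type is the intramolecular Wittig olefination of ortho-acyloxy aroylmethylene phosphoranes, an established way to chromones and flavones, in which an ester normally inert to stabilised ylides reacts because it is held next to the ylide and the product is an aromatic pyranone. Ring C closes by 6-exo-trig attack on the ester carbonyl, C2 keeping the phenyl group and O1 being the former phenol oxygen. No stereocentre is created, and C2' is not at risk because the medium is neutral and aprotic and both oxygens ortho to C8 stay acylated, so neither ammonium formation nor phenol-assisted opening of the C2'–N bond can occur. The step needs site selectivity between two benzoates, and ring A supplies it: only the C8a ester is ortho to the acyl ylide, whereas the C7 ester is meta to it and cannot be reached.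

Step 11
Reactants: 21 (R)-5-methoxy-8-(1-methylpiperidin-2-yl)-4-oxo-2-phenyl-4H-chromen-7-yl benzoate
Product: 22 (R)-7-hydroxy-5-methoxy-8-(1-methylpiperidin-2-yl)-2-phenyl-4H-chromen-4-one
Conditions: K2CO3 (cat.), MeOH, 0 °C to rt; pH 7 buffer work-up
Reagents that add atoms: none
Why: Base-catalysed transesterification with methanol cleaves the aryl benzoate, which is activated as the ester of a vinylogous acid, and frees the C7 phenol under conditions too mild to disturb C2'.

**Compound list**
1 | 5-methoxyresorcinol | COc1cc(O)cc(O)c1 | starting material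
2 | 1-methoxy-3,5-bis(methoxymethoxy)benzene | COCOc1cc(OC)cc(OCOC)c1 | intermediate
3 | [4-methoxy-2,6-bis(methoxymethoxy)phenyl]lithium | [Li]c1c(OCOC)cc(OC)cc1OCOC | intermediate
4 | 4-methoxy-2,6-bis(methoxymethoxy)benzaldehyde | O=Cc1c(OCOC)cc(OC)cc1OCOC | intermediate
5 | (S)-tert-butanesulfinamide | CC(C)(C)[S@](=O)N | starting material
6 | (S,E)-N-[4-methoxy-2,6-bis(methoxymethoxy)benzylidene]-2-methylpropane-2-sulfinamide | CC(C)(C)[S@](=O)/N=C/c1c(OCOC)cc(OC)cc1OCOC | intermediate
7 | 1-bromo-4-chlorobutane | ClCCCCBr | starting material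
8 | 4-chlorobutylmagnesium bromide | ClCCCC[Mg]Br | intermediate
9 | (S)-N-{(1R)-5-chloro-1-[4-methoxy-2,6-bis(methoxymethoxy)phenyl]pentyl}-2-methylpropane-2-sulfinamide | CC(C)(C)[S@](=O)N[C@H](CCCCCl)c1c(OCOC)cc(OC)cc1OCOC | intermediate
10 | (2R)-1-[(S)-tert-butylsulfinyl]-2-[4-methoxy-2,6-bis(methoxymethoxy)phenyl]piperidine | CC(C)(C)[S@](=O)N1CCCC[C@@H]1c2c(OCOC)cc(OC)cc2OCOC | intermediate
11 | (2R)-2-[4-methoxy-2,6-bis(methoxymethoxy)phenyl]piperidine (formed as its hydrochloride, freed in the flask by Et3N) | COc1cc(OCOC)c([C@H]2CCCCN2)c(OCOC)c1 | intermediate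
12 | (2R)-2-[4-methoxy-2,6-bis(methoxymethoxy)phenyl]-1-methylpiperidine | COc1cc(OCOC)c([C@H]2CCCCN2C)c(OCOC)c1 | intermediate
13 | 2-chloro-N-methoxy-N-methylacetamide | CON(C)C(=O)CCl | starting material
14 | {6-methoxy-2,4-bis(methoxymethoxy)-3-[(2R)-1-methylpiperidin-2-yl]phenyl}lithium | COc1cc(OCOC)c([C@H]2CCCCN2C)c(OCOC)c1[Li] | intermediate
15 | 2-chloro-1-{6-methoxy-2,4-bis(methoxymethoxy)-3-[(2R)-1-methylpiperidin-2-yl]phenyl}ethan-1-one | COc1cc(OCOC)c([C@H]2CCCCN2C)c(OCOC)c1C(=O)CCl | intermediate
16 | triphenylphosphine | c1ccc(cc1)P(c1ccccc1)c1ccccc1 | starting material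
17 | (2-{6-methoxy-2,4-bis(methoxymethoxy)-3-[(2R)-1-methylpiperidin-2-yl]phenyl}-2-oxoethyl)triphenylphosphonium chloride | COc1cc(OCOC)c([C@H]2CCCCN2C)c(OCOC)c1C(=O)C[P+](c1ccccc1)(c1ccccc1)c1ccccc1.[Cl-] | intermediate
18 | (2-{2,4-dihydroxy-6-methoxy-3-[(2R)-1-methylpiperidin-2-yl]phenyl}-2-oxoethyl)triphenylphosphonium chloride hydrochloride | COc1cc(O)c([C@H]2CCCCN2C)c(O)c1C(=O)C[P+](c1ccccc1)(c1ccccc1)c1ccccc1.[Cl-].Cl | intermediate
19 | benzoyl chloride | O=C(Cl)c1ccccc1 | starting material
20 | (R)-5-methoxy-2-(1-methylpiperidin-2-yl)-4-[(triphenylphosphoranylidene)acetyl]-1,3-phenylene dibenzoate | COc1cc(OC(=O)c2ccccc2)c([C@H]2CCCCN2C)c(OC(=O)c2ccccc2)c1C(=O)C=P(c1ccccc1)(c1ccccc1)c1ccccc1 | intermediate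
21 | (R)-5-methoxy-8-(1-methylpiperidin-2-yl)-4-oxo-2-phenyl-4H-chromen-7-yl benzoate | COc1cc(OC(=O)c2ccccc2)c([C@H]2CCCCN2C)c2oc(-c3ccccc3)cc(=O)c12 | intermediate
22 | (R)-7-hydroxy-5-methoxy-8-(1-methylpiperidin-2-yl)-2-phenyl-4H-chromen-4-one | COc1cc(O)c([C@H]2CCCCN2C)c2oc(-c3ccccc3)cc(=O)c12 | target

**Step count**
Total: 11 steps. Longest linear sequence: 11 steps, from 1 to 22.

**Steps most likely to fail**

Step 4. The risk is poor or reversed facial selectivity: magnesium may chelate to the ortho methoxymethoxy oxygens in competition with the sulfinyl-bound chair, and addition to the hindered, electron-rich imine may be slow. The fallback sets the stereocentre by catalyst control instead. It sets out from 2, which is lithiated as in step 2 to 3 and added to 5-chloropentanenitrile; addition and ring closure in the same flask, with loss of LiCl, give the cyclic imine 6-[4-methoxy-2,6-bis(methoxymethoxy)phenyl]-2,3,4,5-tetrahydropyridine F1. Asymmetric hydrogenation of F1 with [Ir(COD)Cl]2, a chiral bisphosphine (the ligand enantiomer chosen by screening to deliver the R amine) and H2 gives the free base 11, where the fallback comes back to the route; reductive methylation as in step 6 then gives 12.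

Step 7. The risk is proton transfer from the acidic CH2 of the chloroacetamide to the aryllithium, which returns 12, and self-alkylation of the basic amine by the alpha-chloro ketone while it is handled. The fallback builds the acyl ylide from a carboxylic acid. It sets out from 12, which is lithiated as in step 7 to 14 and quenched with CO2 to give 6-methoxy-2,4-bis(methoxymethoxy)-3-[(2R)-1-methylpiperidin-2-yl]benzoic acid F2. Activation with 1,1'-carbonyldiimidazole gives (1H-imidazol-1-yl){6-methoxy-2,4-bis(methoxymethoxy)-3-[(2R)-1-methylpiperidin-2-yl]phenyl}methanone F3. Acylation of methylenetriphenylphosphorane (two equivalents, from methyltriphenylphosphonium bromide and NaN(SiMe3)2) gives 1-{6-methoxy-2,4-bis(methoxymethoxy)-3-[(2R)-1-methylpiperidin-2-yl]phenyl}-2-(triphenylphosphoranylidene)ethan-1-one F4. Methanolic HCl at rt protonates the ylide and removes both acetals, and the fallback comes back to the route at 18.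

Step 10. The risk is slow ring closure, because the 2,6-disubstituted aroyl ylide is twisted out of conjugation and only weakly nucleophilic, so that benzoyl transfer to the ylide carbon without loss of triphenylphosphine oxide can compete on long heating. The fallback closes ring C at O1–C2 instead. It sets out from 12, which is lithiated as in step 7 to 14 and acylated with N-methoxy-N-methyl-3-phenylpropiolamide to give 1-{6-methoxy-2,4-bis(methoxymethoxy)-3-[(2R)-1-methylpiperidin-2-yl]phenyl}-3-phenylprop-2-yn-1-one F5. Methanolic HCl at rt frees the phenols and gives 1-{2,4-dihydroxy-6-methoxy-3-[(2R)-1-methylpiperidin-2-yl]phenyl}-3-phenylprop-2-yn-1-one F6. Et2NH in EtOH then promotes 6-endo closure of the C8a phenol onto the ynone, and the fallback comes back to the route at 22.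

**Further compounds**
F1 | step 4 | 6-[4-methoxy-2,6-bis(methoxymethoxy)phenyl]-2,3,4,5-tetrahydropyridine | COc1cc(OCOC)c(C2=NCCCC2)c(OCOC)c1
F2 | step 7 | 6-methoxy-2,4-bis(methoxymethoxy)-3-[(2R)-1-methylpiperidin-2-yl]benzoic acid | COc1cc(OCOC)c([C@H]2CCCCN2C)c(OCOC)c1C(=O)O
F3 | step 7 | (1H-imidazol-1-yl){6-methoxy-2,4-bis(methoxymethoxy)-3-[(2R)-1-methylpiperidin-2-yl]phenyl}methanone | COc1cc(OCOC)c([C@H]2CCCCN2C)c(OCOC)c1C(=O)n1ccnc1
F4 | step 7 | 1-{6-methoxy-2,4-bis(methoxymethoxy)-3-[(2R)-1-methylpiperidin-2-yl]phenyl}-2-(triphenylphosphoranylidene)ethan-1-one | COc1cc(OCOC)c([C@H]2CCCCN2C)c(OCOC)c1C(=O)C=P(c1ccccc1)(c1ccccc1)c1ccccc1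
F5 | step 10 | 1-{6-methoxy-2,4-bis(methoxymethoxy)-3-[(2R)-1-methylpiperidin-2-yl]phenyl}-3-phenylprop-2-yn-1-one | COc1cc(OCOC)c([C@H]2CCCCN2C)c(OCOC)c1C(=O)C#Cc1ccccc1
F6 | step 10 | 1-{2,4-dihydroxy-6-methoxy-3-[(2R)-1-methylpiperidin-2-yl]phenyl}-3-phenylprop-2-yn-1-one | COc1cc(O)c([C@H]2CCCCN2C)c(O)c1C(=O)C#Cc1ccccc1
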